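## The problem

Dinklagin A is a flavanone. A resorcinol-type ring A is fused through O1 and C4a/C8a to the pyranone ring C, which carries the ketone at C4, a methylene at C3 and, at C2, a 2,2-dimethyl-2H-chromen-6-yl group (ring B with its annulated pyran). Ring A bears a free hydroxyl at C7 and a prenyl group at C6; direct prenylation of a resorcinol ketone does not give this pattern cleanly, because C8 competes. C2 (S) is the only stereocenter and nothing else in the molecule can relay to it, so a chiral catalyst must set it. It is fragile in two ways: as the β-carbon of a β-aryloxy ketone it is scrambled by base through ring opening to the 2'-hydroxychalcone, and its C–O bond ionises under acid because the pyran oxygen of ring B sits para to it. Acid also threatens the prenyl group next to the free phenol (closure to a chroman) and the chromene alkene, and any oxidant has three alkenes to choose from. The feature that opens the molecule is that C3 is an unsubstituted methylene between C2 and C4. A C3=C4 double bond at the enol ether level is a latent CH2–C=O unit, and it can be made from a vinyl group on C2 and the silyl enol ether of an acetyl group on C4a, both held ortho to each other on ring A. The synthesis must therefore build C2 as an O-aryl, C-vinyl stereocenter before ring C exists and keep the ketone masked until the last step.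

## Retrosynthesis

**Unmasking (17 from 15).** No skeletal bond is cut. The two O–Si bonds of the bis-silyl 2H-chromene 15 are cleaved, and the enol 16 tautomerises to the ketone of 17. Carrying the ketone as a silyl enol ether means the β-aryloxy ketone appears only once, at the end. The phenol and the enol carry the same silyl group so that one acidic fluoride source removes both. The forward step must be neither basic (ring opening at C2) nor strongly acidic (prenyl, C2–O).

**Ring C (15 from 14).** The C3=C4 bond is cut, leading to diene 14 with a vinyl group on C2 and a silyl enol ether on C4a. The neighbouring cuts are weaker for this target. Cutting O1–C2 in the ring-closing step (oxa-Michael addition of a chalcone) puts the stereocenter into a reversible step. Cutting C4–C4a calls for an aryl-metal next to a base-labile β-aryloxy carbonyl. Metathesis is neutral, leaves C2 untouched and gives C4 at the correct oxidation level. The forward reaction must pick two alkenes out of four and must not migrate the allylic ether double bond.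

**Enol ether (14 from 13).** One O–Si bond is cut, leading to the aryl methyl ketone 13. A silyl triflate with an amine base forms the enol ether without a strong base near the allylic, benzylic C2–H.

**The stereocenter (13 from 11 and 8).** The O1–C2 bond is cut. This divides the molecule into a ring A phenol 11 and a linear cinnamyl-type carbonate 8 of similar size. The bond is formed by iridium-catalysed allylic etherification, which gives the branched ether and sets C2 in the same event. An SN2 etherification at a para-alkoxybenzylic carbon, or an SNAr reaction on an activated fluoroarene, would each need a pre-made chiral alcohol. The forward step must be branched-selective, O-selective and face-selective, and the product must not re-ionise.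

**Ring A (11 from 10 from 9).** The aryl–CH2 bond of the prenyl group is cut. The bromine of the commercial bromoresacetophenone 9 already marks C6, so the C6/C8 regiochemistry problem does not arise. The 4-hydroxyl of 9 is silylated selectively to give 10, because the 2-hydroxyl is held in a hydrogen bond to the acetyl group. A Stille coupling of 10 with a prenyl–tin reagent then gives 11.

**Carbonate (8 from 7 from 6 from 5).** These are functional-group changes plus one C=C bond. Aldehyde 5 is homologated by Horner–Wadsworth–Emmons olefination to the (E)-ester 6, reduced to allylic alcohol 7 and acylated to methyl carbonate 8. The iridium catalyst needs the pure (E)-linear carbonate, and the olefination supplies that geometry.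

**Ring B (5 from 3 from 1 and 2).** The pyran of the chromene is cut at the aryl–C4 bond and at O–CMe2. The aryl propargyl ether 3, from phenol 1 and tertiary propargylic chloride 2, rearranges thermally to chromene 5 through the ortho-allenylphenol 4.

## Roads not taken

**Alternative 1:** Rings A and C are cut together, at C8a–C4a and C6–C5, back to the acyclic (E,Z)-dienyne A2. Heating A2 would bring the 1-alkoxy-3-silyloxy diene onto the tethered terminal alkyne in an intramolecular Diels–Alder reaction, and a quinone oxidant would aromatise the cyclohexadiene to the 4-silyloxyflavan A1.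
- Merits: two rings and two C–C bonds form in one step, the tether fixes the ring A substitution pattern, and ring A analogues would be easy to reach. In bonds formed per step this road is better than the chosen plan.
- Weak points: A2 needs two stereocenters, one of which (C4) is later oxidised away. Its electron-rich dienol ether is hydrolytically labile. The alkyne is unactivated, so the cycloaddition needs heat. The quinone oxidant meets a para-alkoxybenzylic ether C–H, a benzylic silyl ether and three alkenes. After A1, C4 must still be desilylated selectively and oxidised before the phenol is freed.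
- Comparison: the chosen plan buys ring A with its oxygens and a bromine at C6 in place, never changes the oxidation state at C4, and ends one step after the key step.

**Alternative 2:** Ring C is cut at O1–C2 and C3–C4. Under a confined chiral Brønsted acid, salicylaldehyde A4 and an orthoformate would give a 4-methoxy ortho-quinone methide, which adds across the vinyl group of vinylchromene A5 to give the cis-4-methoxyflavan A3.
- Merits: this is the most convergent road. Two small fragments are joined, ring C closes, and C2 is set in one catalytic step. In convergence and probably in step count it is better than the chosen plan.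
- Weak points: a strong acid acts on a substrate with a prenyl group, a chromene alkene and an electron-rich styrene prone to cationic oligomerisation. The catalyst must control a bicyclic, para-alkoxy styrene. C4 arrives as a methyl ether that must be cleaved and oxidised to the ketone in the presence of three alkenes and the ionisable C2–O bond, followed by the same base-sensitive phenol release.
- Comparison: the chosen plan delivers C4 at the ketone oxidation level directly from the enol ether, keeps every step after the etherification neutral or mildly acidic, and relies on an asymmetric step whose sense of induction is well mapped for aryl-substituted allyl carbonates.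

**Alternative 3:** Ring C is cut at C4–C4a. Bromine–lithium exchange on the (S)-β-aryloxy N-methoxy-N-methyl amide A7 with an alkyllithium would give an aryllithium that closes onto the amide (Parham cyclisation) to the 7-O-methoxymethyl flavanone A6.
- Merits: the ketone forms directly, the tetrahedral intermediate shields it from the base until quench, and only one deprotection follows. After the key step this road is as short as the chosen plan, and it needs no enol ether.
- Weak points: A7 is a β-aryloxy amide with acidic α-protons, so deprotonation and loss of the aryloxide (destroying C2) compete with the exchange. The acetal on the C7 oxygen must be removed with acid beside the prenyl group and the ionisable C2–O bond. A7 still needs an enantioselective C2–O bond formation at a para-alkoxybenzylic carbon, so the stereochemical problem is not lightened.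
- Comparison: the chosen plan closes the ring with a neutral catalyst, uses fluoride-labile silyl groups, and forms the C2–O bond by a catalytic asymmetric reaction rather than an SN2 displacement on a cation-prone centre.

Key step: step 10

Assumption: the (Sa,S,S) enantiomer of the binaphthol-derived bis(1-phenylethyl)phosphoramidite is taken to give the (S)-branched ether, the same facial sense as for N- and O-nucleophiles on aryl-substituted allyl carbonates. If the sense is opposite, the mirror-image ligand is used and nothing else changes.

## Route

Step 1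
Reactants: 1 4-hydroxybenzaldehyde; 2 3-chloro-3-methylbut-1-yne
Product: 3 4-[(2-methylbut-3-yn-2-yl)oxy]benzaldehyde
Conditions: DBU, CuCl2·2H2O (cat.), MeCN, 0 °C
Reagents that add atoms: none
Why: Copper-catalysed O-propargylation of an acidic phenol with a tertiary propargylic chloride; the copper acetylide/allenylidene pathway avoids the elimination that plagues a plain SN1/SN2 etherification at a tertiary centre.

Step 2
Reactants: 3 4-[(2-methylbut-3-yn-2-yl)oxy]benzaldehyde
Product: 5 2,2-dimethyl-2H-chromene-6-carbaldehyde, via ortho-allenylphenol 4 (not isolated)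
Conditions: PhNEt2, 190 °C
Reagents that add atoms: none
Why: Aryl propargyl ether Claisen rearrangement gives the ortho-allenylphenol 4, which undergoes a [1,5]-hydrogen shift and 6π-electrocyclisation to the 2,2-dimethylchromene; the para-formyl group leaves only the two equivalent ortho positions.

Step 3
Reactants: 5 2,2-dimethyl-2H-chromene-6-carbaldehyde
Product: 6 ethyl (2E)-3-(2,2-dimethyl-2H-chromen-6-yl)prop-2-enoate
Conditions: (EtO)2P(O)CH2CO2Et, NaH, THF, 0 °C to rt
Reagents that add atoms: triethyl phosphonoacetate, CCOC(=O)CP(=O)(OCC)OCC
Why: Horner–Wadsworth–Emmons olefination of an aromatic aldehyde with a stabilised phosphonate anion is reliably (E)-selective, which matters because the iridium step needs the geometrically pure linear carbonate.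

Step 4
Reactants: 6 ethyl (2E)-3-(2,2-dimethyl-2H-chromen-6-yl)prop-2-enoate
Product: 7 (2E)-3-(2,2-dimethyl-2H-chromen-6-yl)prop-2-en-1-ol
Conditions: i-Bu2AlH (2.2 equiv), CH2Cl2, −78 °C; aq. potassium sodium tartrate
Reagents that add atoms: none
Why: 1,2-Reduction of an α,β-unsaturated ester to the allylic alcohol with i-Bu2AlH; neither alkene is touched.

Step 5
Reactants: 7 (2E)-3-(2,2-dimethyl-2H-chromen-6-yl)prop-2-en-1-ol
Product: 8 (2E)-3-(2,2-dimethyl-2H-chromen-6-yl)prop-2-en-1-yl methyl carbonate
Conditions: ClCO2Me, pyridine, CH2Cl2, 0 °C
Reagents that add atoms: methyl chloroformate, COC(=O)Cl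
Why: Standard O-acylation of a primary allylic alcohol; the methyl carbonate is the usual leaving group for iridium-catalysed allylic substitution and releases only CO2 and methoxide.

Step 6
Reactants: 9 1-(5-bromo-2,4-dihydroxyphenyl)ethanone
Product: 10 1-[5-bromo-4-(tert-butyldimethylsilyloxy)-2-hydroxyphenyl]ethanone
Conditions: TBSCl (1.05 equiv), imidazole, CH2Cl2, 0 °C
Reagents that add atoms: tert-butyldimethylsilyl chloride, CC(C)(C)[Si](C)(C)Cl
Why: Selective silylation of the 4-hydroxyl; the 2-hydroxyl is tied up in a hydrogen bond to the acetyl oxygen and is much less nucleophilic.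

Step 7
Reactants: 10 1-[5-bromo-4-(tert-butyldimethylsilyloxy)-2-hydroxyphenyl]ethanone
Product: 11 1-[4-(tert-butyldimethylsilyloxy)-2-hydroxy-5-(3-methylbut-2-en-1-yl)phenyl]ethanone
Conditions: Bu3SnCH2CH=CMe2, Pd(PPh3)4 (5 mol%), toluene, 105 °C
Reagents that add atoms: tributyl(3-methylbut-2-en-1-yl)stannane, CCCC[Sn](CCCC)(CCCC)CC=C(C)C
Why: Stille coupling of an aryl bromide with a prenylstannane under zerovalent palladium; reductive elimination at the less hindered allyl terminus gives the linear prenyl arene at the carbon marked by bromine, and the neutral, fluoride-free medium spares the aryl silyl ether and the chelated phenol.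

Step 8
Reactants: 11 1-[4-(tert-butyldimethylsilyloxy)-2-hydroxy-5-(3-methylbut-2-en-1-yl)phenyl]ethanone; 8 (2E)-3-(2,2-dimethyl-2H-chromen-6-yl)prop-2-en-1-yl methyl carbonate
Product: 13 1-[4-(tert-butyldimethylsilyloxy)-2-{[(1S)-1-(2,2-dimethyl-2H-chromen-6-yl)prop-2-en-1-yl]oxy}-5-(3-methylbut-2-en-1-yl)phenyl]ethanone, via lithium phenoxide 12 (not isolated)
Conditions: 11 (1.5 equiv), LiN(SiMe3)2 (1.0 equiv to 11), THF, 0 °C; then 8, [Ir(cod)Cl]2 (2 mol%), (Sa,S,S)-binaphthol N,N-bis(1-phenylethyl)phosphoramidite (4 mol%; catalyst pre-formed with n-PrNH2 at 50 °C and evaporated), THF, 40–50 °C; stopped when 8 is consumed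
Reagents that add atoms: none
Why: Iridium-catalysed asymmetric allylic etherification: the cyclometalated phosphoramidite complex formed from the monovalent iridium precatalyst ionises the linear carbonate, and the lithium aryloxide 12 attacks the aryl-substituted terminus of the allyl ligand anti to the metal, giving the branched O-allyl ether. The ligand enantiomer fixes the face and hence (S) at the future C2; the acetyl methyl is not deprotonated by one equivalent of amide base.

Step 9
Reactants: 13 1-[4-(tert-butyldimethylsilyloxy)-2-{[(1S)-1-(2,2-dimethyl-2H-chromen-6-yl)prop-2-en-1-yl]oxy}-5-(3-methylbut-2-en-1-yl)phenyl]ethanone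
Product: 14 tert-butyl({1-[4-(tert-butyldimethylsilyloxy)-2-{[(1S)-1-(2,2-dimethyl-2H-chromen-6-yl)prop-2-en-1-yl]oxy}-5-(3-methylbut-2-en-1-yl)phenyl]ethenyl}oxy)dimethylsilane
Conditions: TBSOTf (1.3 equiv), Et3N (3 equiv), CH2Cl2, −78 to 0 °C
Reagents that add atoms: tert-butyldimethylsilyl trifluoromethanesulfonate, CC(C)(C)[Si](C)(C)OS(=O)(=O)C(F)(F)F
Why: Soft enolisation of an aryl methyl ketone (silyl triflate activation, amine deprotonation) gives the terminal silyl enol ether; the excess amine keeps the medium non-acidic for the ionisable allylic benzylic ether, and no strong base meets the C–H next to oxygen.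

Step 10
Reactants: 14 tert-butyl({1-[4-(tert-butyldimethylsilyloxy)-2-{[(1S)-1-(2,2-dimethyl-2H-chromen-6-yl)prop-2-en-1-yl]oxy}-5-(3-methylbut-2-en-1-yl)phenyl]ethenyl}oxy)dimethylsilane
Product: 15 (2S)-4,7-bis(tert-butyldimethylsilyloxy)-2-(2,2-dimethyl-2H-chromen-6-yl)-6-(3-methylbut-2-en-1-yl)-2H-chromene
Conditions: RuCl2(=CHPh)(PCy3)(H2IMes) (second-generation Grubbs catalyst, 5–10 mol%), 1,4-benzoquinone (10 mol%), degassed toluene (5 mM), 60 °C, argon sparge
Reagents that add atoms: none
Why: The ruthenium benzylidene exchanges onto the monosubstituted vinyl group, the only unhindered terminal alkene, to give an alkylidene at the future C3; this adds intramolecularly to the 1,1-disubstituted silyl enol ether through a ruthenacyclobutane with ruthenium on the terminal CH2, and cycloreversion forms C3=C4 and a ruthenium methylidene that carries the chain, with ethylene swept out by the argon stream. The closest known reactions are ring-closing metathesis of silyl enol ethers with terminal alkenes to cyclic silyl enol ethers, and of aryl allyl ethers with ortho alkenyl groups to 2H-chromenes. Ring C closes as a six-membered ring by ring-closing olefin metathesis, helped by the ortho placement of both alkenes on ring A. No stereocenter is formed; C2, set in step 8, is not involved because the catalyst is neutral and does not ionise the allylic ether. The step needs site selectivity among four alkenes, and the substrate secures it: the prenyl group sits para to O1 and the chromene alkene lies in ring B, so neither can reach the alkylidene intramolecularly, and both are too substituted to compete intermolecularly at this dilution. Benzoquinone intercepts ruthenium hydrides that could migrate the allylic ether double bond, and the moderate temperature keeps thermal ring opening of the 2H-chromene out of reach. The air-sensitive product is taken directly into step 11.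

Step 11
Reactants: 15 (2S)-4,7-bis(tert-butyldimethylsilyloxy)-2-(2,2-dimethyl-2H-chromen-6-yl)-6-(3-methylbut-2-en-1-yl)-2H-chromene
Product: 17 dinklagin A [(2S)-2-(2,2-dimethyl-2H-chromen-6-yl)-7-hydroxy-6-(3-methylbut-2-en-1-yl)-2,3-dihydro-4H-chromen-4-one], via 4-hydroxy-2H-chromene enol 16 (not isolated)
Conditions: HF·pyridine, excess pyridine, THF, 0 °C to rt
Reagents that add atoms: none
Why: Fluoride-mediated desilylation of the silyl enol ether and the aryl silyl ether in a weakly acidic buffer; the enol 16 is protonated at C3 to the ketone without a free enolate or phenoxide persisting, so the base-induced ring opening that would racemise C2 is avoided, and the buffer is too weak an acid to add the phenol across the prenyl alkene.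

## Compound list

1 | 4-hydroxybenzaldehyde | O=Cc1ccc(O)cc1 | starting material
2 | 3-chloro-3-methylbut-1-yne | CC(C)(Cl)C#C | starting material
3 | 4-[(2-methylbut-3-yn-2-yl)oxy]benzaldehyde | O=Cc1ccc(OC(C)(C)C#C)cc1 | intermediate
4 | 4-hydroxy-3-(3-methylbuta-1,2-dien-1-yl)benzaldehyde | CC(C)=C=Cc1cc(C=O)ccc1O | intermediate (not isolated)
5 | 2,2-dimethyl-2H-chromene-6-carbaldehyde | O=Cc1ccc2c(c1)C=CC(C)(C)O2 | intermediate
6 | ethyl (2E)-3-(2,2-dimethyl-2H-chromen-6-yl)prop-2-enoate | CCOC(=O)/C=C/c1ccc2c(c1)C=CC(C)(C)O2 | intermediate
7 | (2E)-3-(2,2-dimethyl-2H-chromen-6-yl)prop-2-en-1-ol | OC/C=C/c1ccc2c(c1)C=CC(C)(C)O2 | intermediate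
8 | (2E)-3-(2,2-dimethyl-2H-chromen-6-yl)prop-2-en-1-yl methyl carbonate | COC(=O)OC/C=C/c1ccc2c(c1)C=CC(C)(C)O2 | intermediate
9 | 1-(5-bromo-2,4-dihydroxyphenyl)ethanone | CC(=O)c1cc(Br)c(O)cc1O | starting material
10 | 1-[5-bromo-4-(tert-butyldimethylsilyloxy)-2-hydroxyphenyl]ethanone | CC(=O)c1cc(Br)c(O[Si](C)(C)C(C)(C)C)cc1O | intermediate
11 | 1-[4-(tert-butyldimethylsilyloxy)-2-hydroxy-5-(3-methylbut-2-en-1-yl)phenyl]ethanone | CC(=O)c1cc(CC=C(C)C)c(O[Si](C)(C)C(C)(C)C)cc1O | intermediate
12 | lithium 2-acetyl-5-(tert-butyldimethylsilyloxy)-4-(3-methylbut-2-en-1-yl)phenoxide | [Li+].CC(=O)c1cc(CC=C(C)C)c(O[Si](C)(C)C(C)(C)C)cc1[O-] | intermediate (not isolated)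
13 | 1-[4-(tert-butyldimethylsilyloxy)-2-{[(1S)-1-(2,2-dimethyl-2H-chromen-6-yl)prop-2-en-1-yl]oxy}-5-(3-methylbut-2-en-1-yl)phenyl]ethanone | CC(C)=CCc1cc(C(C)=O)c(cc1O[Si](C)(C)C(C)(C)C)O[C@@H](C=C)c1ccc2c(c1)C=CC(C)(C)O2 | intermediate
14 | tert-butyl({1-[4-(tert-butyldimethylsilyloxy)-2-{[(1S)-1-(2,2-dimethyl-2H-chromen-6-yl)prop-2-en-1-yl]oxy}-5-(3-methylbut-2-en-1-yl)phenyl]ethenyl}oxy)dimethylsilane | CC(C)=CCc1cc(C(=C)O[Si](C)(C)C(C)(C)C)c(cc1O[Si](C)(C)C(C)(C)C)O[C@@H](C=C)c1ccc2c(c1)C=CC(C)(C)O2 | intermediate
15 | (2S)-4,7-bis(tert-butyldimethylsilyloxy)-2-(2,2-dimethyl-2H-chromen-6-yl)-6-(3-methylbut-2-en-1-yl)-2H-chromene | CC(C)=CCc1cc2c(cc1O[Si](C)(C)C(C)(C)C)O[C@H](c1ccc3c(c1)C=CC(C)(C)O3)C=C2O[Si](C)(C)C(C)(C)C | intermediate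
16 | (2S)-2-(2,2-dimethyl-2H-chromen-6-yl)-6-(3-methylbut-2-en-1-yl)-2H-chromene-4,7-diol | CC(C)=CCc1cc2c(cc1O)O[C@H](c1ccc3c(c1)C=CC(C)(C)O3)C=C2O | intermediate (not isolated)
17 | dinklagin A, (2S)-2-(2,2-dimethyl-2H-chromen-6-yl)-7-hydroxy-6-(3-methylbut-2-en-1-yl)-2,3-dihydro-4H-chromen-4-one | CC(C)=CCc1cc2c(cc1O)O[C@H](c1ccc3c(c1)C=CC(C)(C)O3)CC2=O | target

## Step count and risks

Total steps: 11. Longest linear sequence: 9 steps (steps 1 to 5 and 8 to 11, from 4-hydroxybenzaldehyde). Steps 6 and 7 form the second branch.

**Step 10 (key step).**
- Risk: loss of site selectivity, if the propagating ruthenium methylidene or ethylene engages the prenyl alkene and truncates it by loss of isobutylene.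
- Risk: double-bond migration in the allylic ether by ruthenium hydrides, which would erase C2.
- Risk: slow closure onto the hindered, electron-rich enol ether, so that intermolecular coupling of the vinyl groups takes over.
- Fallback: install the prenyl group after the ring is closed, so that the metathesis substrate has no prenyl alkene. Bromophenol 10 is deprotonated with LiN(SiMe3)2 to lithium 2-acetyl-4-bromo-5-(tert-butyldimethylsilyloxy)phenoxide F1. This is coupled with carbonate 8 under the iridium conditions of step 8 to give the (S)-branched bromo ether 1-[5-bromo-4-(tert-butyldimethylsilyloxy)-2-{[(1S)-1-(2,2-dimethyl-2H-chromen-6-yl)prop-2-en-1-yl]oxy}phenyl]ethanone F2. Enol silylation with TBSOTf and Et3N gives the bromo diene F3. Ring closure with RuCl2(=CHPh)(PCy3)(H2IMes) gives (2S)-6-bromo-4,7-bis(tert-butyldimethylsilyloxy)-2-(2,2-dimethyl-2H-chromen-6-yl)-2H-chromene F4. Stille coupling of F4 with tributyl(3-methylbut-2-en-1-yl)stannane and Pd(PPh3)4 rejoins the route at 15. The endocyclic C2–O bond of F4 lies close to the plane of the C3=C4 alkene and is therefore poorly aligned for ionisation by zerovalent palladium.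

**Step 8.**
- Risk: low reactivity of the chelated, electron-poor ortho-acetyl phenoxide towards the allyl iridium intermediate.
- Risk: erosion of enantiopurity and branched-to-linear isomerisation, because the product pairs a good aryloxide leaving group with an electron-rich aryl group and can re-ionise on the catalyst.
- Fallback: set C2 in a resolved alcohol and form the C–O bond by SN2 displacement with inversion. Aldehyde 5 is treated with CH2=CHMgBr to give racemic 1-(2,2-dimethyl-2H-chromen-6-yl)prop-2-en-1-ol F5. Lipase-catalysed acetylation (immobilised Candida antarctica lipase B, vinyl acetate) converts the (R)-enantiomer to (1R)-1-(2,2-dimethyl-2H-chromen-6-yl)prop-2-en-1-yl acetate F6, which is separated from the unreacted (S)-alcohol. Methanolysis of F6 (K2CO3, MeOH) gives (1R)-1-(2,2-dimethyl-2H-chromen-6-yl)prop-2-en-1-ol F7. Mitsunobu etherification of F7 with phenol 11 (PPh3, diisopropyl azodicarboxylate, toluene, 0 °C) inverts the centre and rejoins the route at 13. Leakage through an allyl cation (racemisation, SN2' product) is this fallback's own weak point, so it is run cold in a non-polar solvent.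

**Step 7.**
- Risk: allylic transposition during transmetalation or reductive elimination, giving the 1,1-dimethylallyl isomer.
- Risk: slow oxidative addition into the electron-rich aryl bromide.
- Risk: loss of the para-acyl aryl silyl ether at high temperature.
- Fallback: separate the C–C coupling from the build-up of the trisubstituted alkene. Bromide 10 is coupled with allyltributylstannane (Pd(PPh3)4, toluene, 100 °C), where transposition is degenerate, to give 1-[5-allyl-4-(tert-butyldimethylsilyloxy)-2-hydroxyphenyl]ethanone F8. Cross-metathesis of F8 with excess 2-methylbut-2-ene and RuCl2(=CHPh)(PCy3)(H2IMes) in CH2Cl2 at 40 °C gives the prenyl group and rejoins the route at 11.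

**Step 11.**
- Risk: reversible opening of ring C through the enolate or phenoxide if the medium turns basic, which racemises C2.
- Risk: acid-induced addition of the freed 7-hydroxyl across the prenyl alkene if the medium is too acidic or the hindered aryl silyl ether needs forcing.
- Fallback: release the two groups in separate operations. The enol ether of 15, far more acid-labile than the aryl silyl ether, is hydrolysed with oxalic acid in wet THF at 0 °C to (2S)-7-(tert-butyldimethylsilyloxy)-2-(2,2-dimethyl-2H-chromen-6-yl)-6-(3-methylbut-2-en-1-yl)chroman-4-one F9. The phenolic silyl ether of F9 is then cleaved with KHF2 in MeOH at rt, a near-neutral reagent selective for aryl silyl ethers, rejoining the route at 17.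

## Further compounds

F1 | step 10 | lithium 2-acetyl-4-bromo-5-(tert-butyldimethylsilyloxy)phenoxide | [Li+].CC(=O)c1cc(Br)c(O[Si](C)(C)C(C)(C)C)cc1[O-]
F2 | step 10 | 1-[5-bromo-4-(tert-butyldimethylsilyloxy)-2-{[(1S)-1-(2,2-dimethyl-2H-chromen-6-yl)prop-2-en-1-yl]oxy}phenyl]ethanone | CC(=O)c1cc(Br)c(O[Si](C)(C)C(C)(C)C)cc1O[C@@H](C=C)c1ccc2c(c1)C=CC(C)(C)O2
F3 | step 10 | tert-butyl({1-[5-bromo-4-(tert-butyldimethylsilyloxy)-2-{[(1S)-1-(2,2-dimethyl-2H-chromen-6-yl)prop-2-en-1-yl]oxy}phenyl]ethenyl}oxy)dimethylsilane | C=C(O[Si](C)(C)C(C)(C)C)c1cc(Br)c(O[Si](C)(C)C(C)(C)C)cc1O[C@@H](C=C)c1ccc2c(c1)C=CC(C)(C)O2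
F4 | step 10 | (2S)-6-bromo-4,7-bis(tert-butyldimethylsilyloxy)-2-(2,2-dimethyl-2H-chromen-6-yl)-2H-chromene | Brc1cc2c(cc1O[Si](C)(C)C(C)(C)C)O[C@H](c1ccc3c(c1)C=CC(C)(C)O3)C=C2O[Si](C)(C)C(C)(C)C
F5 | step 8 | racemic 1-(2,2-dimethyl-2H-chromen-6-yl)prop-2-en-1-ol | C=CC(O)c1ccc2c(c1)C=CC(C)(C)O2
F6 | step 8 | (1R)-1-(2,2-dimethyl-2H-chromen-6-yl)prop-2-en-1-yl acetate | CC(=O)O[C@H](C=C)c1ccc2c(c1)C=CC(C)(C)O2
F7 | step 8 | (1R)-1-(2,2-dimethyl-2H-chromen-6-yl)prop-2-en-1-ol | O[C@H](C=C)c1ccc2c(c1)C=CC(C)(C)O2
F8 | step 7 | 1-[5-allyl-4-(tert-butyldimethylsilyloxy)-2-hydroxyphenyl]ethanone | CC(=O)c1cc(CC=C)c(O[Si](C)(C)C(C)(C)C)cc1O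
F9 | step 11 | (2S)-7-(tert-butyldimethylsilyloxy)-2-(2,2-dimethyl-2H-chromen-6-yl)-6-(3-methylbut-2-en-1-yl)chroman-4-one | CC(C)=CCc1cc2c(cc1O[Si](C)(C)C(C)(C)C)O[C@H](c1ccc3c(c1)C=CC(C)(C)O3)CC2=O
A1 | alternative 1 | (2S,4R)-trans-4,7-bis(tert-butyldimethylsilyloxy)-2-(2,2-dimethyl-2H-chromen-6-yl)-6-(3-methylbut-2-en-1-yl)chromane | CC(C)=CCc1cc2c(cc1O[Si](C)(C)C(C)(C)C)O[C@H](c1ccc3c(c1)C=CC(C)(C)O3)C[C@H]2O[Si](C)(C)C(C)(C)C
A2 | alternative 1 | tert-butyl({(3R,5S)-5-(2,2-dimethyl-2H-chromen-6-yl)-5-[(1E,3Z)-3-(tert-butyldimethylsilyloxy)-7-methylocta-1,3,6-trien-1-yloxy]pent-1-yn-3-yl}oxy)dimethylsilane | C#C[C@H](O[Si](C)(C)C(C)(C)C)C[C@@H](c1ccc2c(c1)C=CC(C)(C)O2)O/C=C/C(O[Si](C)(C)C(C)(C)C)=C/CC=C(C)C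
A3 | alternative 2 | (2S,4S)-cis-2-(2,2-dimethyl-2H-chromen-6-yl)-4-methoxy-6-(3-methylbut-2-en-1-yl)-7-(triisopropylsilyloxy)chromane | CC(C)=CCc1cc2c(cc1O[Si](C(C)C)(C(C)C)C(C)C)O[C@H](c1ccc3c(c1)C=CC(C)(C)O3)C[C@@H]2OC
A4 | alternative 2 | 2-hydroxy-5-(3-methylbut-2-en-1-yl)-4-(triisopropylsilyloxy)benzaldehyde | CC(C)=CCc1cc(C=O)c(O)cc1O[Si](C(C)C)(C(C)C)C(C)C
A5 | alternative 2 | 6-ethenyl-2,2-dimethyl-2H-chromene | C=Cc1ccc2c(c1)C=CC(C)(C)O2
A6 | alternative 3 | (2S)-2-(2,2-dimethyl-2H-chromen-6-yl)-7-(methoxymethoxy)-6-(3-methylbut-2-en-1-yl)chroman-4-one | CC(C)=CCc1cc2c(cc1OCOC)O[C@H](c1ccc3c(c1)C=CC(C)(C)O3)CC2=O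
A7 | alternative 3 | (3S)-3-[2-bromo-5-(methoxymethoxy)-4-(3-methylbut-2-en-1-yl)phenoxy]-3-(2,2-dimethyl-2H-chromen-6-yl)-N-methoxy-N-methylpropanamide | CC(C)=CCc1cc(Br)c(cc1OCOC)O[C@H](c1ccc2c(c1)C=CC(C)(C)O2)CC(=O)N(C)OC
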